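The cyclopentanol ring D (C15, C17, C19, C20, C24; atoms numbered along the target SMILES) is cut at C17–C19 and at the ring-fusion bond C15–C24, which turns it into an acyclic allyl dienyl ether. One operation restores both bonds: a [3,3] shift joins quaternary C15 to C24, and rhodium then adds the new aldehyde C–H across the freed 1,1-disubstituted alkene, closing the ring at C17–C19. The step exploits the six-atom array C15=C17–O–C19–C20=C24 latent in ring D, with the carbinol carbon next to the quaternary carbon. Ring C then comes from ring-closing metathesis and ring B from a McMurry coupling onto a separately built ring A.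

Key step: step 4

Remark on numbering: C1–C26 and O18 follow the atom order of the target SMILES (C1 methyl on C2; C7, C12, C16 methyls on C6, C11, C15; C21–C23 isopropyl on C20). Ring A = C3–C6, C8; ring B = C2, C3, C8–C11, C13, C26; ring C = C13–C15, C24–C26; ring D = C15, C17, C19, C20, C24.
Remark on chirality: the key step is not enantioselective. Compounds 7 and 8 are racemic (SMILES show the enantiomer carried on), and the absolute configuration of the ring D fragment is fixed in step 5.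

Step 1
Reactants: 1 4-{[tert-butyl(dimethyl)silyl]oxy}but-2-yn-1-ol
Product: 2 (2E)-4-{[tert-butyl(dimethyl)silyl]oxy}-2-(propan-2-yl)but-2-en-1-ol
Conditions: iPrMgCl (3.5 equiv), CuI (10 mol %), THF, 0 → 40 °C; aq. NH4Cl
Reagents that add atoms: isopropylmagnesium chloride CC(C)[Mg]Cl
Why: Copper-assisted anti-carbomagnesiation of the propargylic alkoxide puts isopropyl on the carbon next to CH2OH through a five-membered magnesium chelate, so protonation gives the E alkene with CH2OH and CH2OSi trans.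

Step 2
Reactants: 3 but-1-en-3-yne
Product: 5 (1E)-1-iodo-2-methylbuta-1,3-diene, via dienylalane 4 (not isolated)
Conditions: Me3Al, Cp2ZrCl2 (25 mol %), CH2Cl2, 0 → 25 °C; then I2, THF, −30 °C
Reagents that add atoms: trimethylaluminium C[Al](C)C; iodine II
Why: Negishi syn-carboalumination of the terminal alkyne gives the E dienylalane, and iodinolysis of the C–Al bond proceeds with retention.

Step 3
Reactants: 2 (2E)-4-{[tert-butyl(dimethyl)silyl]oxy}-2-(propan-2-yl)but-2-en-1-ol; 5 (1E)-1-iodo-2-methylbuta-1,3-diene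
Product: 6 tert-butyl(dimethyl){[(2E)-4-{[(1E)-2-methylbuta-1,3-dien-1-yl]oxy}-3-(propan-2-yl)but-2-en-1-yl]oxy}silane
Conditions: CuI (10 mol %), 3,4,7,8-tetramethyl-1,10-phenanthroline (20 mol %), Cs2CO3, toluene, 80 °C
Reagents that add atoms: none
Why: Copper-catalysed Ullmann-type C–O coupling of an alkenyl iodide with an allylic alcohol retains both alkene geometries, below the temperature at which the ether rearranges.

Step 4
Reactants: 6 tert-butyl(dimethyl){[(2E)-4-{[(1E)-2-methylbuta-1,3-dien-1-yl]oxy}-3-(propan-2-yl)but-2-en-1-yl]oxy}silane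
Product: 8 rac-(2R,3S,4S)-3-({[tert-butyl(dimethyl)silyl]oxy}methyl)-2-ethenyl-2-methyl-4-(propan-2-yl)cyclopentan-1-one, via aldehyde 7 (not isolated)
Conditions: [Rh(cod)Cl]2 (2.5 mol %), dppe (5.5 mol %), AgBF4 (5 mol %), 1,2-dichlorobenzene, 130 °C, sealed tube
Reagents that add atoms: none
Why: Heating effects a concerted [3,3]-sigmatropic Claisen shift through a chair transition state to the α-quaternary aldehyde 7 (C15–C24 bond), whose formyl C–H adds oxidatively to cationic rhodium; hydrometalation of the 1,1-disubstituted alkene and C–C reductive elimination from a six-membered acyl–rhodium–alkyl metallacycle then form C17–C19. The closest known reaction type is the rhodium-catalysed tandem Claisen rearrangement–hydroacylation of allyl vinyl ethers to cyclopentanones. Ring D is the only ring closed, by anti-Markovnikov intramolecular hydroacylation in which both alkene carbons end in the ring (5-endo mode through the metallacycle). C15 and C24 are set relative to each other by the chair transition state and the two E double bonds (methyl pseudoaxial, ethenyl and silyloxymethyl pseudoequatorial), and C20 by the metallacycle, where cationic rhodium–diphosphine should place isopropyl trans to the C24 substituent. The step needs hydroacylation to outrun Cope rearrangement of the 1,5-diene aldehyde and decarbonylation, which the chelating diphosphine and the fast five-ring closure of a 4-pentenal should secure, and it must use the C19=C20 alkene, since the ethenyl group could only give a cyclobutanone. No absolute control is exerted, so 8 forms as a racemate with the relative configuration of the target.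

Step 5
Reactants: 8 rac-(2R,3S,4S)-3-({[tert-butyl(dimethyl)silyl]oxy}methyl)-2-ethenyl-2-methyl-4-(propan-2-yl)cyclopentan-1-one
Product: 9 (1R,2R,3S,4S)-3-({[tert-butyl(dimethyl)silyl]oxy}methyl)-2-ethenyl-2-methyl-4-(propan-2-yl)cyclopentan-1-ol
Conditions: (S)-Me-CBS oxazaborolidine (20 mol %), catecholborane, toluene, −78 → −40 °C; separation of diastereomers on silica
Reagents that add atoms: none
Why: Corey–Bakshi–Shibata reduction is catalyst-controlled on the α-quaternary ketone (quaternary side as large group), so both enantiomers of 8 give a (1R)-carbinol: the enantiomer shown gives 9 with hydroxyl cis to the C15 methyl, the other gives a separable trans diastereomer, which fixes the absolute configuration at the cost of half the material.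

Step 6
Reactants: 9 (1R,2R,3S,4S)-3-({[tert-butyl(dimethyl)silyl]oxy}methyl)-2-ethenyl-2-methyl-4-(propan-2-yl)cyclopentan-1-ol
Product: 10 tert-butyl{[(1R,2R,3S,4S)-3-({[tert-butyl(dimethyl)silyl]oxy}methyl)-2-ethenyl-2-methyl-4-(propan-2-yl)cyclopentyl]oxy}dimethylsilane
Conditions: tBuMe2SiOTf, 2,6-lutidine, CH2Cl2, 0 °C
Reagents that add atoms: tert-butyldimethylsilyl triflate CC(C)(C)[Si](C)(C)OS(=O)(=O)C(F)(F)F
Why: The silyl triflate silylates the hindered neopentylic secondary alcohol, which must be masked because the free alkoxide would later displace the C25 leaving group.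

Step 7
Reactants: 10 tert-butyl{[(1R,2R,3S,4S)-3-({[tert-butyl(dimethyl)silyl]oxy}methyl)-2-ethenyl-2-methyl-4-(propan-2-yl)cyclopentyl]oxy}dimethylsilane
Product: 11 [(1S,2R,3R,5S)-3-{[tert-butyl(dimethyl)silyl]oxy}-2-ethenyl-2-methyl-5-(propan-2-yl)cyclopentyl]methanol
Conditions: camphorsulfonic acid (10 mol %), MeOH/CH2Cl2, 0 °C
Reagents that add atoms: none
Why: Acid-catalysed methanolysis cleaves the unhindered primary silyl ether much faster than the neopentylic secondary one.

Step 8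
Reactants: 11 [(1S,2R,3R,5S)-3-{[tert-butyl(dimethyl)silyl]oxy}-2-ethenyl-2-methyl-5-(propan-2-yl)cyclopentyl]methanol
Product: 12 tert-butyl{[(1R,2R,3S,4S)-2-ethenyl-3-(iodomethyl)-2-methyl-4-(propan-2-yl)cyclopentyl]oxy}dimethylsilane
Conditions: I2, PPh3, imidazole, CH2Cl2, 0 → 25 °C
Reagents that add atoms: iodine II
Why: Appel-type iodination converts the primary alcohol to the iodide without touching the stereocentres.

Step 9
Reactants: 13 2-bromo-3-methylcyclopent-2-en-1-one
Product: 14 (1S)-2-bromo-3-methylcyclopent-2-en-1-ol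
Conditions: (R)-Me-CBS oxazaborolidine (10 mol %), BH3·SMe2, THF, −20 °C
Reagents that add atoms: none
Why: Corey–Bakshi–Shibata reduction with the bromoalkenyl side as the large group gives the (1S)-allylic alcohol, the stereocentre (C3) that later controls C6 and C8.

Step 10
Reactants: 15 {[(2E)-4-bromobut-2-en-1-yl]oxy}methylbenzene
Product: 16 ({[(2R)-2-methylbut-3-en-1-yl]oxy}methyl)benzene
Conditions: MeMgBr, CuBr·SMe2 (1 mol %), Taniaphos ligand (1.1 mol %; the enantiomer that gives the R product), CH2Cl2, −75 °C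
Reagents that add atoms: methylmagnesium bromide C[Mg]Br
Why: Copper-catalysed asymmetric allylic alkylation (SN2′) with a methyl Grignard reagent gives the branched product and sets C11 by ligand control.

Step 11
Reactants: 16 ({[(2R)-2-methylbut-3-en-1-yl]oxy}methyl)benzene; 14 (1S)-2-bromo-3-methylcyclopent-2-en-1-ol
Product: 18 (1S)-2-[(3R)-4-(benzyloxy)-3-methylbutyl]-3-methylcyclopent-2-en-1-ol, via alkylborane 17 (not isolated)
Conditions: 9-BBN, THF, 25 °C; then 14, Pd(dppf)Cl2 (5 mol %), AsPh3, Cs2CO3, DMF/H2O, 25 °C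
Reagents that add atoms: none
Why: Anti-Markovnikov hydroboration of the terminal alkene followed by B-alkyl Suzuki–Miyaura coupling with the alkenyl bromide forms C8–C9 without touching either stereocentre.

Step 12
Reactants: 18 (1S)-2-[(3R)-4-(benzyloxy)-3-methylbutyl]-3-methylcyclopent-2-en-1-ol
Product: 19 (1S,2S,3S)-2-[(3R)-4-(benzyloxy)-3-methylbutyl]-3-methylcyclopentan-1-ol
Conditions: [Ir(cod)(PCy3)(py)]PF6 (5 mol %), H2 (4 atm), CH2Cl2, 25 °C
Reagents that add atoms: none
Why: Hydroxyl-directed hydrogenation of the tetrasubstituted alkene delivers both hydrogens on the face of the C3 hydroxyl, so the C6 methyl and the C8 chain become cis to each other and trans to the hydroxyl.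

Step 13
Reactants: 19 (1S,2S,3S)-2-[(3R)-4-(benzyloxy)-3-methylbutyl]-3-methylcyclopentan-1-ol
Product: 20 {[(1S,2S,3S)-2-[(3R)-4-(benzyloxy)-3-methylbutyl]-3-methylcyclopentyl]oxy}triethylsilane
Conditions: Et3SiCl, imidazole, DMF, 0 °C
Reagents that add atoms: chlorotriethylsilane CC[Si](Cl)(CC)CC
Why: Silylation stores C3 at the alcohol oxidation level, because the cis-2,3-disubstituted ketone would epimerise at C8 if carried through the following steps.

Step 14
Reactants: 20 {[(1S,2S,3S)-2-[(3R)-4-(benzyloxy)-3-methylbutyl]-3-methylcyclopentyl]oxy}triethylsilane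
Product: 21 (2R)-2-methyl-4-[(1S,2S,5S)-2-methyl-5-(triethylsilyloxy)cyclopentyl]butan-1-ol
Conditions: H2 (1 atm), Pd/C, EtOAc, 25 °C
Reagents that add atoms: none
Why: Hydrogenolysis removes the benzyl ether at a stage where no alkene is present and leaves the silyl ether intact.

Step 15
Reactants: 21 (2R)-2-methyl-4-[(1S,2S,5S)-2-methyl-5-(triethylsilyloxy)cyclopentyl]butan-1-ol
Product: 22 (2R)-2-methyl-4-[(1S,2S,5S)-2-methyl-5-(triethylsilyloxy)cyclopentyl]butanal
Conditions: Dess–Martin periodinane, NaHCO3, CH2Cl2, 0 → 25 °C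
Reagents that add atoms: none
Why: Buffered Dess–Martin oxidation gives the α-branched aldehyde without epimerising C11.

Step 16
Reactants: 22 (2R)-2-methyl-4-[(1S,2S,5S)-2-methyl-5-(triethylsilyloxy)cyclopentyl]butanal
Product: 23 triethyl{[(1S,2S,3S)-3-methyl-2-[(3R)-3-methylpent-4-yn-1-yl]cyclopentyl]oxy}silane
Conditions: dimethyl (1-diazo-2-oxopropyl)phosphonate, K2CO3, MeOH, 0 → 25 °C
Reagents that add atoms: dimethyl (1-diazo-2-oxopropyl)phosphonate COP(=O)(OC)C(=[N+]=[N-])C(C)=O
Why: Ohira–Bestmann (Seyferth–Gilbert) homologation turns the aldehyde into the terminal alkyne under base mild enough to preserve the propargylic centre C11.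

Step 17
Reactants: 23 triethyl{[(1S,2S,3S)-3-methyl-2-[(3R)-3-methylpent-4-yn-1-yl]cyclopentyl]oxy}silane
Product: 25 methyl (2E,4R)-3,4-dimethyl-6-[(1S,2S,5S)-2-methyl-5-(triethylsilyloxy)cyclopentyl]hex-2-enoate, via alkenylalane 24 (not isolated)
Conditions: Me3Al, Cp2ZrCl2 (20 mol %), CH2Cl2, 0 → 25 °C; then ClCO2Me, 0 °C
Reagents that add atoms: trimethylaluminium C[Al](C)C; methyl chloroformate COC(Cl)=O
Why: Negishi syn-carboalumination and acylation of the alkenylalane with retention give the E enoate in which the new methyl is cis to the ester, as the next step requires.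

Step 18
Reactants: 25 methyl (2E,4R)-3,4-dimethyl-6-[(1S,2S,5S)-2-methyl-5-(triethylsilyloxy)cyclopentyl]hex-2-enoate; 12 tert-butyl{[(1R,2R,3S,4S)-2-ethenyl-3-(iodomethyl)-2-methyl-4-(propan-2-yl)cyclopentyl]oxy}dimethylsilane
Product: 27 methyl (4R)-2-{[(1S,2R,3R,5S)-3-{[tert-butyl(dimethyl)silyl]oxy}-2-ethenyl-2-methyl-5-(propan-2-yl)cyclopentyl]methyl}-4-methyl-3-methylidene-6-[(1S,2S,5S)-2-methyl-5-(triethylsilyloxy)cyclopentyl]hexanoate (both C2 epimers), via lithium dienolate 26 (not isolated)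
Conditions: LiN(iPr)2, THF, −78 °C; HMPA; then 12, −78 → −20 °C
Reagents that add atoms: none
Why: Deconjugative alkylation: the amide base removes a proton from the methyl cis to the ester and the dienolate reacts at its α-carbon with the primary iodide, forming C25–C26 and the 1,1-disubstituted alkene; C26 is not controlled here and is set in step 20.

Step 19
Reactants: 27 methyl (4R)-2-{[(1S,2R,3R,5S)-3-{[tert-butyl(dimethyl)silyl]oxy}-2-ethenyl-2-methyl-5-(propan-2-yl)cyclopentyl]methyl}-4-methyl-3-methylidene-6-[(1S,2S,5S)-2-methyl-5-(triethylsilyloxy)cyclopentyl]hexanoate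
Product: 28 methyl (1R,3S,3aS,7aS)-1-{[tert-butyl(dimethyl)silyl]oxy}-7a-methyl-6-{(2R)-4-[(1S,2S,5S)-2-methyl-5-(triethylsilyloxy)cyclopentyl]butan-2-yl}-3-(propan-2-yl)-2,3,3a,4,5,7a-hexahydro-1H-indene-5-carboxylate (both C5 epimers)
Conditions: second-generation Hoveyda–Grubbs catalyst (10 mol %), toluene, 80 °C
Reagents that add atoms: none
Why: Ring-closing metathesis between the ethenyl group on C15 and the 1,1-disubstituted alkene closes the six-membered ring C as the trisubstituted C13=C14 alkene with loss of ethene.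

Step 20
Reactants: 28 methyl (1R,3S,3aS,7aS)-1-{[tert-butyl(dimethyl)silyl]oxy}-7a-methyl-6-{(2R)-4-[(1S,2S,5S)-2-methyl-5-(triethylsilyloxy)cyclopentyl]butan-2-yl}-3-(propan-2-yl)-2,3,3a,4,5,7a-hexahydro-1H-indene-5-carboxylate
Product: 30 methyl (1R,3S,3aS,5S,7aS)-1-{[tert-butyl(dimethyl)silyl]oxy}-7a-methyl-6-{(2R)-4-[(1S,2S,5S)-2-methyl-5-(triethylsilyloxy)cyclopentyl]butan-2-yl}-3-(propan-2-yl)-2,3,3a,4,5,7a-hexahydro-1H-indene-5-carboxylate, via potassium dienolate 29 (not isolated)
Conditions: KN(SiMe3)2, THF, −78 °C; then AcOH, −78 °C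
Reagents that add atoms: none
Why: Kinetic α-protonation of the exocyclic ester dienolate should occur axially on the face opposite the axial C15 methyl (as in α-face protonation of steroidal dienolates), which converges both epimers to H26 cis to H24 and keeps the alkene out of conjugation.

Step 21
Reactants: 30 methyl (1R,3S,3aS,5S,7aS)-1-{[tert-butyl(dimethyl)silyl]oxy}-7a-methyl-6-{(2R)-4-[(1S,2S,5S)-2-methyl-5-(triethylsilyloxy)cyclopentyl]butan-2-yl}-3-(propan-2-yl)-2,3,3a,4,5,7a-hexahydro-1H-indene-5-carboxylate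
Product: 32 1-[(1R,3S,3aS,5S,7aS)-1-{[tert-butyl(dimethyl)silyl]oxy}-6-{(2R)-4-[(1S,2S,5S)-5-hydroxy-2-methylcyclopentyl]butan-2-yl}-7a-methyl-3-(propan-2-yl)-2,3,3a,4,5,7a-hexahydro-1H-inden-5-yl]ethan-1-one, via enol ether 31 (not isolated)
Conditions: Cp2Ti(μ-Cl)(μ-CH2)AlMe2, pyridine, THF/toluene, −40 → 0 °C; then 1 M HCl, THF, 0 → 25 °C
Reagents that add atoms: Cp2Ti(μ-Cl)(μ-CH2)AlMe2 (Tebbe reagent) C[Al-]1(C)C[Ti](C2C=CC=C2)(C2C=CC=C2)[Cl+]1; water O
Why: Tebbe methylenation (pyridine releases titanocene methylidene, which undergoes [2+2] addition to the ester carbonyl and cycloreversion) turns the ester into its methyl enol ether without base, and aqueous acid hydrolyses it to the methyl ketone and removes the triethylsilyl ether while the neopentylic tert-butyldimethylsilyl ether survives; the bridging chloride of the reagent is drawn with formal charges on chlorine and aluminium.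

Step 22
Reactants: 32 1-[(1R,3S,3aS,5S,7aS)-1-{[tert-butyl(dimethyl)silyl]oxy}-6-{(2R)-4-[(1S,2S,5S)-5-hydroxy-2-methylcyclopentyl]butan-2-yl}-7a-methyl-3-(propan-2-yl)-2,3,3a,4,5,7a-hexahydro-1H-inden-5-yl]ethan-1-one
Product: 33 (2S,3S)-2-{(3R)-3-[(1R,3S,3aS,5S,7aS)-5-acetyl-1-{[tert-butyl(dimethyl)silyl]oxy}-7a-methyl-3-(propan-2-yl)-2,3,3a,4,5,7a-hexahydro-1H-inden-6-yl]butyl}-3-methylcyclopentan-1-one
Conditions: Dess–Martin periodinane, NaHCO3, CH2Cl2, 0 → 25 °C
Reagents that add atoms: none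
Why: Buffered Dess–Martin oxidation unveils the ring A ketone only now, under neutral conditions that should not epimerise the cis C8 centre or C26.

Step 23
Reactants: 33 (2S,3S)-2-{(3R)-3-[(1R,3S,3aS,5S,7aS)-5-acetyl-1-{[tert-butyl(dimethyl)silyl]oxy}-7a-methyl-3-(propan-2-yl)-2,3,3a,4,5,7a-hexahydro-1H-inden-6-yl]butyl}-3-methylcyclopentan-1-one
Product: 34 O18-tert-butyldimethylsilyl ether of aspergilol C
Conditions: TiCl3(DME)1.5, Zn–Cu couple, DME, reflux, slow addition of 33
Reagents that add atoms: none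
Why: Intramolecular McMurry reductive coupling of the methyl ketone (C2) with the cyclopentanone (C3) on low-valent titanium forms the tetrasubstituted C2=C3 alkene and ring B, whose Z geometry the eight-membered ring enforces.

Step 24
Reactants: 34 O18-tert-butyldimethylsilyl ether of aspergilol C
Product: 35 aspergilol C
Conditions: Bu4NF, THF, 50 °C
Reagents that add atoms: none
Why: Fluoride cleaves the hindered secondary silyl ether and releases the C17 alcohol without affecting the two alkenes.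

Compound list
1 | 4-{[tert-butyl(dimethyl)silyl]oxy}but-2-yn-1-ol | OCC#CCO[Si](C)(C)C(C)(C)C | starting material
2 | (2E)-4-{[tert-butyl(dimethyl)silyl]oxy}-2-(propan-2-yl)but-2-en-1-ol | OC/C(C(C)C)=C/CO[Si](C)(C)C(C)(C)C | intermediate
3 | but-1-en-3-yne (vinylacetylene) | C=CC#C | starting material
4 | dimethyl[(1E)-2-methylbuta-1,3-dien-1-yl]alane (not isolated) | C=C/C(C)=C/[Al](C)C | intermediate
5 | (1E)-1-iodo-2-methylbuta-1,3-diene | C=C/C(C)=C/I | intermediate
6 | tert-butyl(dimethyl){[(2E)-4-{[(1E)-2-methylbuta-1,3-dien-1-yl]oxy}-3-(propan-2-yl)but-2-en-1-yl]oxy}silane | C=C/C(C)=C/OC/C(C(C)C)=C/CO[Si](C)(C)C(C)(C)C | intermediate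
7 | rac-(2R,3S)-3-({[tert-butyl(dimethyl)silyl]oxy}methyl)-2-ethenyl-2-methyl-4-(propan-2-yl)pent-4-enal (not isolated; one enantiomer drawn) | C=C[C@@](C)(C=O)[C@@H](CO[Si](C)(C)C(C)(C)C)C(=C)C(C)C | intermediate
8 | rac-(2R,3S,4S)-3-({[tert-butyl(dimethyl)silyl]oxy}methyl)-2-ethenyl-2-methyl-4-(propan-2-yl)cyclopentan-1-one (one enantiomer drawn) | C=C[C@@]1(C)C(=O)C[C@@H](C(C)C)[C@@H]1CO[Si](C)(C)C(C)(C)C | intermediate
9 | (1R,2R,3S,4S)-3-({[tert-butyl(dimethyl)silyl]oxy}methyl)-2-ethenyl-2-methyl-4-(propan-2-yl)cyclopentan-1-ol | C=C[C@@]1(C)[C@H](O)C[C@@H](C(C)C)[C@@H]1CO[Si](C)(C)C(C)(C)C | intermediate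
10 | tert-butyl{[(1R,2R,3S,4S)-3-({[tert-butyl(dimethyl)silyl]oxy}methyl)-2-ethenyl-2-methyl-4-(propan-2-yl)cyclopentyl]oxy}dimethylsilane | C=C[C@@]1(C)[C@H](O[Si](C)(C)C(C)(C)C)C[C@@H](C(C)C)[C@@H]1CO[Si](C)(C)C(C)(C)C | intermediate
11 | [(1S,2R,3R,5S)-3-{[tert-butyl(dimethyl)silyl]oxy}-2-ethenyl-2-methyl-5-(propan-2-yl)cyclopentyl]methanol | C=C[C@@]1(C)[C@H](O[Si](C)(C)C(C)(C)C)C[C@@H](C(C)C)[C@@H]1CO | intermediate
12 | tert-butyl{[(1R,2R,3S,4S)-2-ethenyl-3-(iodomethyl)-2-methyl-4-(propan-2-yl)cyclopentyl]oxy}dimethylsilane | C=C[C@@]1(C)[C@H](O[Si](C)(C)C(C)(C)C)C[C@@H](C(C)C)[C@@H]1CI | intermediate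
13 | 2-bromo-3-methylcyclopent-2-en-1-one | CC1=C(Br)C(=O)CC1 | starting material
14 | (1S)-2-bromo-3-methylcyclopent-2-en-1-ol | O[C@H]1CCC(C)=C1Br | intermediate
15 | {[(2E)-4-bromobut-2-en-1-yl]oxy}methylbenzene | BrC/C=C/COCc1ccccc1 | starting material
16 | ({[(2R)-2-methylbut-3-en-1-yl]oxy}methyl)benzene | C=C[C@@H](C)COCc1ccccc1 | intermediate
17 | 9-[(3R)-4-(benzyloxy)-3-methylbutyl]-9-borabicyclo[3.3.1]nonane (not isolated) | C[C@H](CCB1C2CCCC1CCC2)COCc1ccccc1 | intermediate
18 | (1S)-2-[(3R)-4-(benzyloxy)-3-methylbutyl]-3-methylcyclopent-2-en-1-ol | O[C@H]1CCC(C)=C1CC[C@@H](C)COCc1ccccc1 | intermediate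
19 | (1S,2S,3S)-2-[(3R)-4-(benzyloxy)-3-methylbutyl]-3-methylcyclopentan-1-ol | O[C@H]1CC[C@H](C)[C@@H]1CC[C@@H](C)COCc1ccccc1 | intermediate
20 | {[(1S,2S,3S)-2-[(3R)-4-(benzyloxy)-3-methylbutyl]-3-methylcyclopentyl]oxy}triethylsilane | CC[Si](CC)(CC)O[C@H]1CC[C@H](C)[C@@H]1CC[C@@H](C)COCc1ccccc1 | intermediate
21 | (2R)-2-methyl-4-[(1S,2S,5S)-2-methyl-5-(triethylsilyloxy)cyclopentyl]butan-1-ol | CC[Si](CC)(CC)O[C@H]1CC[C@H](C)[C@@H]1CC[C@@H](C)CO | intermediate
22 | (2R)-2-methyl-4-[(1S,2S,5S)-2-methyl-5-(triethylsilyloxy)cyclopentyl]butanal | CC[Si](CC)(CC)O[C@H]1CC[C@H](C)[C@@H]1CC[C@@H](C)C=O | intermediate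
23 | triethyl{[(1S,2S,3S)-3-methyl-2-[(3R)-3-methylpent-4-yn-1-yl]cyclopentyl]oxy}silane | CC[Si](CC)(CC)O[C@H]1CC[C@H](C)[C@@H]1CC[C@@H](C)C#C | intermediate
24 | dimethyl{(1E,3R)-2,3-dimethyl-5-[(1S,2S,5S)-2-methyl-5-(triethylsilyloxy)cyclopentyl]pent-1-en-1-yl}alane (not isolated) | CC[Si](CC)(CC)O[C@H]1CC[C@H](C)[C@@H]1CC[C@@H](C)/C(C)=C/[Al](C)C | intermediate
25 | methyl (2E,4R)-3,4-dimethyl-6-[(1S,2S,5S)-2-methyl-5-(triethylsilyloxy)cyclopentyl]hex-2-enoate | CC[Si](CC)(CC)O[C@H]1CC[C@H](C)[C@@H]1CC[C@@H](C)/C(C)=C/C(=O)OC | intermediate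
26 | lithium dienolate of 25 (γ-deprotonated at the 3-methyl; not isolated) | [Li+].C=C([C@H](C)CC[C@H]1[C@@H](C)CC[C@@H]1O[Si](CC)(CC)CC)C=C([O-])OC | intermediate
27 | methyl (4R)-2-{[(1S,2R,3R,5S)-3-{[tert-butyl(dimethyl)silyl]oxy}-2-ethenyl-2-methyl-5-(propan-2-yl)cyclopentyl]methyl}-4-methyl-3-methylidene-6-[(1S,2S,5S)-2-methyl-5-(triethylsilyloxy)cyclopentyl]hexanoate (both C2 epimers, C2 = C26 of the target) | COC(=O)C(C[C@H]1[C@H](C(C)C)C[C@@H](O[Si](C)(C)C(C)(C)C)[C@]1(C)C=C)C(=C)[C@H](C)CC[C@H]1[C@@H](C)CC[C@@H]1O[Si](CC)(CC)CC | intermediate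
28 | methyl (1R,3S,3aS,7aS)-1-{[tert-butyl(dimethyl)silyl]oxy}-7a-methyl-6-{(2R)-4-[(1S,2S,5S)-2-methyl-5-(triethylsilyloxy)cyclopentyl]butan-2-yl}-3-(propan-2-yl)-2,3,3a,4,5,7a-hexahydro-1H-indene-5-carboxylate (both C5 epimers, C5 = C26 of the target) | COC(=O)C1C[C@H]2[C@H](C(C)C)C[C@@H](O[Si](C)(C)C(C)(C)C)[C@]2(C)C=C1[C@H](C)CC[C@H]1[C@@H](C)CC[C@@H]1O[Si](CC)(CC)CC | intermediate
29 | potassium dienolate of 28 (exocyclic at C26; not isolated) | [K+].COC([O-])=C1C[C@H]2[C@H](C(C)C)C[C@@H](O[Si](C)(C)C(C)(C)C)[C@]2(C)C=C1[C@H](C)CC[C@H]1[C@@H](C)CC[C@@H]1O[Si](CC)(CC)CC | intermediate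
30 | methyl (1R,3S,3aS,5S,7aS)-1-{[tert-butyl(dimethyl)silyl]oxy}-7a-methyl-6-{(2R)-4-[(1S,2S,5S)-2-methyl-5-(triethylsilyloxy)cyclopentyl]butan-2-yl}-3-(propan-2-yl)-2,3,3a,4,5,7a-hexahydro-1H-indene-5-carboxylate | COC(=O)[C@H]1C[C@H]2[C@H](C(C)C)C[C@@H](O[Si](C)(C)C(C)(C)C)[C@]2(C)C=C1[C@H](C)CC[C@H]1[C@@H](C)CC[C@@H]1O[Si](CC)(CC)CC | intermediate
31 | methyl enol ether of 30 (CO2Me replaced by C(=CH2)OMe; not isolated) | COC(=C)[C@H]1C[C@H]2[C@H](C(C)C)C[C@@H](O[Si](C)(C)C(C)(C)C)[C@]2(C)C=C1[C@H](C)CC[C@H]1[C@@H](C)CC[C@@H]1O[Si](CC)(CC)CC | intermediate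
32 | 1-[(1R,3S,3aS,5S,7aS)-1-{[tert-butyl(dimethyl)silyl]oxy}-6-{(2R)-4-[(1S,2S,5S)-5-hydroxy-2-methylcyclopentyl]butan-2-yl}-7a-methyl-3-(propan-2-yl)-2,3,3a,4,5,7a-hexahydro-1H-inden-5-yl]ethan-1-one | CC(=O)[C@H]1C[C@H]2[C@H](C(C)C)C[C@@H](O[Si](C)(C)C(C)(C)C)[C@]2(C)C=C1[C@H](C)CC[C@H]1[C@@H](C)CC[C@@H]1O | intermediate
33 | (2S,3S)-2-{(3R)-3-[(1R,3S,3aS,5S,7aS)-5-acetyl-1-{[tert-butyl(dimethyl)silyl]oxy}-7a-methyl-3-(propan-2-yl)-2,3,3a,4,5,7a-hexahydro-1H-inden-6-yl]butyl}-3-methylcyclopentan-1-one | CC(=O)[C@H]1C[C@H]2[C@H](C(C)C)C[C@@H](O[Si](C)(C)C(C)(C)C)[C@]2(C)C=C1[C@H](C)CC[C@H]1[C@@H](C)CCC1=O | intermediate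
34 | O18-tert-butyldimethylsilyl ether of aspergilol C | C/C1=C2\CC[C@H](C)[C@@H]2CC[C@@H](C)C2=C[C@@]3(C)[C@H](O[Si](C)(C)C(C)(C)C)C[C@@H](C(C)C)[C@@H]3C[C@@H]21 | intermediate
35 | aspergilol C | C/C1=C2\CC[C@H](C)[C@@H]2CC[C@@H](C)C2=C[C@@]3(C)[C@H](O)C[C@@H](C(C)C)[C@@H]3C[C@@H]21 | target

Total step count: 24 steps.
Longest linear sequence: 15 steps (13 → step 9, steps 11–17, then steps 18–24; the branch from 15 is equally long; the ring D branch from 1 is 14 steps).

Steps most likely to fail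

Step 4. The Claisen aldehyde is a 3-formyl-1,5-diene, so Cope rearrangement to the conjugated enal, or decarbonylation of the acyl–rhodium hydride at 130 °C, may consume it before the ring closes; alkene isomerisation by rhodium hydride is a further drain. The fallback separates the two bond formations and keeps everything cold. It sets out from 6: triisobutylaluminium in CH2Cl2 (−78 → 0 °C) promotes the Claisen shift through the same chair array and reduces the aldehyde as it forms, giving the racemic primary alcohol F1. Dess–Martin oxidation then gives aldehyde 7 as an isolated compound, and cationic [Rh(nbd)(dppe)]BF4 (activated with H2) in CH2Cl2 at 25 °C effects the hydroacylation well below the Cope threshold. The sequence returns to the route at 8.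

Step 20. The protonation may show poor facial selectivity, because the axial C15 methyl is only in a 1,4-relationship to C26, or may occur at the γ-carbon and pull the alkene into conjugation; thermodynamic equilibration would probably favour the wrong, pseudoaxial ester. The fallback sets C26 before ring C is closed, by auxiliary control, starting from 25 and 11 and returning at 30. Saponification of 25 (LiOH) gives the acid F2, which is converted through its pivalic mixed anhydride and lithiated (4S)-4-benzyl-1,3-oxazolidin-2-one into the imide F3. Alcohol 11 is turned into the triflate F4 (Tf2O, 2,6-lutidine), which is reactive enough for an imide enolate. NaN(SiMe3)2 deprotonates F3 at the methyl cis to the carbonyl, and the chelated Z-dienolate is alkylated by F4 at the α-carbon on the face opposite the benzyl group (Evans alkylation), giving the imide F5 with the required C26 configuration. Ring-closing metathesis as in step 19 gives the bicyclic imide F6, and MeOMgBr in MeOH removes the auxiliary to give 30.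

Step 23. The eight-membered ring with a tetrasubstituted alkene is the hardest closure of the route: intermolecular coupling may compete, and the hot Lewis-acidic titanium medium may enolise the ketones, epimerising C8 or C26 or moving the C13=C14 alkene into conjugation with the acetyl group. The fallback splits the coupling into a low-temperature C–C bond formation and a separate deoxygenation, starting from 33. SmI2 in THF (−78 → 0 °C) gives the cis-pinacol F7 by intramolecular ketyl coupling, 1,1′-thiocarbonyldiimidazole converts it into the cyclic thionocarbonate F8, and Corey–Winter fragmentation with 1,3-dimethyl-2-phenyl-1,3,2-diazaphospholidine at 40 °C gives the tetrasubstituted alkene 34, where the fallback rejoins the route.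

Further compounds
F1 | step 4 | rac-(2R,3S)-3-({[tert-butyl(dimethyl)silyl]oxy}methyl)-2-ethenyl-2-methyl-4-(propan-2-yl)pent-4-en-1-ol (one enantiomer drawn) | C=C[C@@](C)(CO)[C@@H](CO[Si](C)(C)C(C)(C)C)C(=C)C(C)C
F2 | step 20 | (2E,4R)-3,4-dimethyl-6-[(1S,2S,5S)-2-methyl-5-(triethylsilyloxy)cyclopentyl]hex-2-enoic acid | CC[Si](CC)(CC)O[C@H]1CC[C@H](C)[C@@H]1CC[C@@H](C)/C(C)=C/C(=O)O
F3 | step 20 | (4S)-4-benzyl-3-{(2E,4R)-3,4-dimethyl-6-[(1S,2S,5S)-2-methyl-5-(triethylsilyloxy)cyclopentyl]hex-2-enoyl}-1,3-oxazolidin-2-one | CC[Si](CC)(CC)O[C@H]1CC[C@H](C)[C@@H]1CC[C@@H](C)/C(C)=C/C(=O)N1[C@@H](Cc2ccccc2)COC1=O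
F4 | step 20 | [(1S,2R,3R,5S)-3-{[tert-butyl(dimethyl)silyl]oxy}-2-ethenyl-2-methyl-5-(propan-2-yl)cyclopentyl]methyl trifluoromethanesulfonate | C=C[C@@]1(C)[C@H](O[Si](C)(C)C(C)(C)C)C[C@@H](C(C)C)[C@@H]1COS(=O)(=O)C(F)(F)F
F5 | step 20 | (4S)-4-benzyl-3-acyl-1,3-oxazolidin-2-one analogue of 27 (imide in place of the methyl ester, single C26 epimer with the target configuration) | O=C(N1[C@@H](Cc2ccccc2)COC1=O)[C@@H](C[C@H]1[C@H](C(C)C)C[C@@H](O[Si](C)(C)C(C)(C)C)[C@]1(C)C=C)C(=C)[C@H](C)CC[C@H]1[C@@H](C)CC[C@@H]1O[Si](CC)(CC)CC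
F6 | step 20 | (4S)-4-benzyl-3-acyl-1,3-oxazolidin-2-one analogue of 30 (imide in place of the methyl ester) | O=C(N1[C@@H](Cc2ccccc2)COC1=O)[C@H]1C[C@H]2[C@H](C(C)C)C[C@@H](O[Si](C)(C)C(C)(C)C)[C@]2(C)C=C1[C@H](C)CC[C@H]1[C@@H](C)CC[C@@H]1O[Si](CC)(CC)CC
F7 | step 23 | C2,C3-cis-diol of 34 (C2=C3 replaced by C2(OH)–C3(OH); configuration at C2 and C3 not defined) | CC1(O)C2(O)CC[C@H](C)[C@@H]2CC[C@@H](C)C2=C[C@@]3(C)[C@H](O[Si](C)(C)C(C)(C)C)C[C@@H](C(C)C)[C@@H]3C[C@@H]21
F8 | step 23 | cyclic thionocarbonate of diol F7 | CC12OC(=S)OC13CC[C@H](C)[C@@H]3CC[C@@H](C)C3=C[C@@]4(C)[C@H](O[Si](C)(C)C(C)(C)C)C[C@@H](C(C)C)[C@@H]4C[C@@H]32
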